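## Retrosynthetic overview

- **Feature.** On ring A (the benzene ring of the tetrahydroisoquinoline), three neighbouring carbons carry the C6 methoxy group, the C5–C1' biaryl bond and the C4a–C4 chain. Read from C5, this is the blocked-ortho / ipso / free-ortho pattern that an ortho-substituted aryl iodide gives in a palladium/norbornene (Catellani) reaction.
- **Key disconnection.** C4a–C4 and C5–C1' are cut together. The three pieces are 1-iodo-2,4-dimethoxybenzene, the 4,5-dimethoxy-7-methylnaphth-1-yl pinacol boronate, and (S)-2-methyl-1-tosylaziridine. The aziridine brings the ring nitrogen, C3, C4 and the only stereocentre, and comes from L-alaninol.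
- **Endgame.** C1 enters as formaldehyde, and the C1–C8a bond closes ring B by an N-sulfonyl Pictet–Spengler reaction at the carbon para to C6-OMe and ortho to C8-OMe. The N–S bond is then cleaved reductively.
- **Boronate.** The second naphthalene ring is closed anionically from an o-allyl diethylbenzamide, itself made by directed ortho-metalation of the amide of 2-methoxy-4-methylbenzoic acid. Naphthol-directed para-bromination, O-methylation and Miyaura borylation follow.
- **Ring order.** Aziridine (step 1, opened again in the key step), naphthalene ring (step 4), ring B (step 9).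

Key step: step 8

Assumption: the SMILES fixes only C3 (S) and leaves the hindered C5–C1' axis undefined, so only C3 is controlled and the product is taken as whatever mixture of atropodiastereomers forms, separable by chromatography at the last two stages if one is wanted.

## Route

Step 1
Reactants: 1 L-alaninol, (S)-2-aminopropan-1-ol
Product: 3 (S)-2-methyl-1-tosylaziridine, via N,O-ditosyl-L-alaninol 2 (not isolated)
Conditions: TsCl (2.5 equiv), KOH, CH2Cl2/H2O, rt
Reagents that add atoms: p-toluenesulfonyl chloride, Cc1ccc(S(=O)(=O)Cl)cc1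
Why: N- and O-sulfonylation followed by intramolecular SN2 displacement of the primary tosylate by the sulfonamide anion (Wenker-type aziridine synthesis) should occur only at CH2, so the S carbon of alaninol is carried over unchanged.

Step 2
Reactants: 4 2-methoxy-4-methylbenzoic acid
Product: 6 N,N-diethyl-2-methoxy-4-methylbenzamide, via acid chloride 5 (not isolated)
Conditions: (COCl)2, cat. DMF, CH2Cl2, 0 °C → rt; then Et2NH, Et3N, CH2Cl2, 0 °C
Reagents that add atoms: diethylamine, CCNCC; oxalyl chloride, O=C(Cl)C(=O)Cl (chlorine of 5 only)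
Why: Standard acid chloride formation and amine acylation install the diethylamide, which serves both as the directing group and as the later acyl electrophile.

Step 3
Reactants: 6 N,N-diethyl-2-methoxy-4-methylbenzamide
Product: 9 2-allyl-N,N-diethyl-6-methoxy-4-methylbenzamide, via aryllithium 7 (not isolated), via arylmagnesium bromide 8 (not isolated)
Conditions: s-BuLi, TMEDA, THF, −78 °C; MgBr2·OEt2, −78 °C → rt; allyl bromide, 0 °C → rt
Reagents that add atoms: allyl bromide, C=CCBr; s-BuLi, CCC(C)[Li] (lithium of 7 only); MgBr2, Br[Mg]Br (MgBr of 8 only)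
Why: Directed ortho-metalation should occur at the only free position next to the tertiary amide, and lithium-to-magnesium exchange tempers the basicity of the anion so that allylation proceeds cleanly.

Step 4
Reactants: 9 2-allyl-N,N-diethyl-6-methoxy-4-methylbenzamide
Product: 11 8-methoxy-6-methylnaphthalen-1-ol, via 8-methoxy-6-methylnaphthalen-1(2H)-one 10 (not isolated)
Conditions: LiN(iPr)2 (2.2 equiv), THF, −78 °C → rt; then aq HCl
Reagents that add atoms: none
Why: In this anionic aromatic ring annulation of an o-allylbenzamide, deprotonation of the benzylic-allylic CH2 gives an allyl anion whose terminal carbon acylates on the neighbouring amide, and loss of diethylamide followed by enolisation of 10 gives the naphthol.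

Step 5
Reactants: 11 8-methoxy-6-methylnaphthalen-1-ol
Product: 12 4-bromo-8-methoxy-6-methylnaphthalen-1-ol
Conditions: NBS (1.0 equiv), MeCN, 0 °C, dark
Reagents that add atoms: N-bromosuccinimide, O=C1CCC(=O)N1Br
Why: In this electrophilic aromatic bromination the free OH is the strongest donor and should direct NBS in polar MeCN to its para carbon C4 on the methyl-free ring, which is why bromination precedes O-methylation.

Step 6
Reactants: 12 4-bromo-8-methoxy-6-methylnaphthalen-1-ol
Product: 13 1-bromo-4,5-dimethoxy-7-methylnaphthalene
Conditions: MeI, K2CO3, DMF, rt → 40 °C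
Reagents that add atoms: iodomethane, CI
Why: Williamson O-methylation of the peri hydrogen-bonded naphtholate should go to completion in a dipolar solvent, and the aryl bromide is inert under these conditions.

Step 7
Reactants: 13 1-bromo-4,5-dimethoxy-7-methylnaphthalene
Product: 14 2-(4,5-dimethoxy-7-methylnaphthalen-1-yl)-4,4,5,5-tetramethyl-1,3,2-dioxaborolane
Conditions: B2pin2, PdCl2(dppf) (5 mol %), KOAc, 1,4-dioxane, 90 °C
Reagents that add atoms: bis(pinacolato)diboron, CC1(C)OB(OC1(C)C)B1OC(C)(C)C(C)(C)O1
Why: Miyaura borylation converts the aryl bromide into the pinacol ester, a form that resists protodeboronation better than the free acid of this electron-rich naphthalene.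

Step 8
Reactants: 15 1-iodo-2,4-dimethoxybenzene; 3 (S)-2-methyl-1-tosylaziridine (1.5 equiv); 14 2-(4,5-dimethoxy-7-methylnaphthalen-1-yl)-4,4,5,5-tetramethyl-1,3,2-dioxaborolane (2 equiv)
Product: 16 (S)-N-{1-[2-(4,5-dimethoxy-7-methylnaphthalen-1-yl)-3,5-dimethoxyphenyl]propan-2-yl}-4-methylbenzenesulfonamide
Conditions: Pd(OAc)2 (10 mol %), SPhos (20 mol %), norbornene (2 equiv), K2CO3 (3 equiv), 1,4-dioxane/H2O (10:1), 80 °C
Reagents that add atoms: none
Why: Proposed new method: zerovalent palladium inserts into the C–I bond of 15, norbornene carbopalladation and carbonate-assisted C–H cleavage at the only free ortho carbon (future C4a) give the five-membered aryl–norbornyl palladacycle, this opens 3 by SN2-type oxidative addition at the unsubstituted CH2 to tetravalent palladium, reductive elimination makes C4a–C4, and with both ortho positions filled norbornene leaves by β-carbon elimination so that the divalent arylpalladium is transmetalated by 14 and reductively eliminates to make C5–C1'. The closest known reaction types are the Catellani ortho-alkylation of aryl iodides with N-sulfonylaziridines (ended by Heck or C–N coupling) and the Catellani ortho-alkylation with alkyl halides ended by Suzuki–Miyaura coupling, whose pairing with a peri-hindered naphthylboronate has not been shown. No ring is closed and no stereocentre is created, because the C–N bond that breaks is the one at CH2, so the alaninol-derived carbon (future C3) keeps its S configuration while the new biaryl axis forms without control. Single alkylation is secured by the C2 methoxy group of 15 (future C6-OMe), which blocks the second ortho site and provides the ortho effect needed for norbornene extrusion, and the electron-rich iodide is a poor oxidant for the palladacycle, so self-arylation should lose to aziridine opening. Premature Suzuki coupling of 15 is disfavoured because norbornene insertion is faster than transmetalation of the hindered boronate. The critical chemoselectivity is transmetalation against ipso C–N closure of the pendant sulfonamide to a 2-methylindoline, and it is addressed by the double charge of 14, by water (which forms the reactive hydroxyboronate and keeps much of the sulfonamide protonated under the mild carbonate base) and by SPhos, which speeds coupling of di-ortho-substituted arylpalladium species.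

Step 9
Reactants: 16 (S)-N-{1-[2-(4,5-dimethoxy-7-methylnaphthalen-1-yl)-3,5-dimethoxyphenyl]propan-2-yl}-4-methylbenzenesulfonamide
Product: 18 (S)-5-(4,5-dimethoxy-7-methylnaphthalen-1-yl)-6,8-dimethoxy-3-methyl-2-tosyl-1,2,3,4-tetrahydroisoquinoline, via N-hydroxymethyl sulfonamide 17 (not isolated)
Conditions: (CH2O)n (1.5 equiv), TFA, CH2Cl2, 0 °C → rt
Reagents that add atoms: paraformaldehyde (as formaldehyde), C=O
Why: In this N-sulfonyl Pictet–Spengler reaction, acid ionises hemiaminal 17 to an N-sulfonyliminium ion that should be captured 6-endo-trig by the only free ortho carbon (C8a, para to C6-OMe and ortho to C8-OMe) faster than any intermolecular attack, and C3 is not involved.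

Step 10
Reactants: 18 (S)-5-(4,5-dimethoxy-7-methylnaphthalen-1-yl)-6,8-dimethoxy-3-methyl-2-tosyl-1,2,3,4-tetrahydroisoquinoline
Product: 19 (S)-5-(4,5-dimethoxy-7-methylnaphthalen-1-yl)-6,8-dimethoxy-3-methyl-1,2,3,4-tetrahydroisoquinoline (target)
Conditions: Mg turnings (excess), MeOH, sonication, rt → 40 °C
Reagents that add atoms: none
Why: Reductive desulfonylation by single-electron transfer from Mg in MeOH should cleave the N–S bond to the amine and the sulfinate while the aryl ethers, the electron-rich naphthalene and the C3 stereocentre stay untouched.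

## Compound list

1 | L-alaninol, (S)-2-aminopropan-1-ol | C[C@H](N)CO | starting material
2 | (S)-2-(tosylamino)propyl tosylate (N,O-ditosyl-L-alaninol) | C[C@H](NS(=O)(=O)c1ccc(C)cc1)COS(=O)(=O)c1ccc(C)cc1 | intermediate
3 | (S)-2-methyl-1-tosylaziridine | C[C@H]1CN1S(=O)(=O)c1ccc(C)cc1 | intermediate
4 | 2-methoxy-4-methylbenzoic acid | COc1cc(C)ccc1C(=O)O | starting material
5 | 2-methoxy-4-methylbenzoyl chloride | COc1cc(C)ccc1C(=O)Cl | intermediate
6 | N,N-diethyl-2-methoxy-4-methylbenzamide | CCN(CC)C(=O)c1ccc(C)cc1OC | intermediate
7 | [2-(diethylcarbamoyl)-3-methoxy-5-methylphenyl]lithium | [Li]c1cc(C)cc(OC)c1C(=O)N(CC)CC | intermediate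
8 | [2-(diethylcarbamoyl)-3-methoxy-5-methylphenyl]magnesium bromide | Br[Mg]c1cc(C)cc(OC)c1C(=O)N(CC)CC | intermediate
9 | 2-allyl-N,N-diethyl-6-methoxy-4-methylbenzamide | C=CCc1cc(C)cc(OC)c1C(=O)N(CC)CC | intermediate
10 | 8-methoxy-6-methylnaphthalen-1(2H)-one | O=C1CC=Cc2cc(C)cc(OC)c21 | intermediate
11 | 8-methoxy-6-methylnaphthalen-1-ol | COc1cc(C)cc2cccc(O)c12 | intermediate
12 | 4-bromo-8-methoxy-6-methylnaphthalen-1-ol | COc1cc(C)cc2c(Br)ccc(O)c12 | intermediate
13 | 1-bromo-4,5-dimethoxy-7-methylnaphthalene | COc1ccc(Br)c2cc(C)cc(OC)c12 | intermediate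
14 | 2-(4,5-dimethoxy-7-methylnaphthalen-1-yl)-4,4,5,5-tetramethyl-1,3,2-dioxaborolane | COc1ccc(B2OC(C)(C)C(C)(C)O2)c2cc(C)cc(OC)c12 | intermediate
15 | 1-iodo-2,4-dimethoxybenzene | COc1ccc(I)c(OC)c1 | starting material
16 | (S)-N-{1-[2-(4,5-dimethoxy-7-methylnaphthalen-1-yl)-3,5-dimethoxyphenyl]propan-2-yl}-4-methylbenzenesulfonamide | COc1cc(OC)c(-c2ccc(OC)c3c(OC)cc(C)cc23)c(C[C@H](C)NS(=O)(=O)c2ccc(C)cc2)c1 | intermediate
17 | (S)-N-(hydroxymethyl) derivative of 16 | COc1cc(OC)c(-c2ccc(OC)c3c(OC)cc(C)cc23)c(C[C@H](C)N(CO)S(=O)(=O)c2ccc(C)cc2)c1 | intermediate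
18 | (S)-5-(4,5-dimethoxy-7-methylnaphthalen-1-yl)-6,8-dimethoxy-3-methyl-2-tosyl-1,2,3,4-tetrahydroisoquinoline | COc1cc(OC)c(-c2ccc(OC)c3c(OC)cc(C)cc23)c2c1CN(S(=O)(=O)c1ccc(C)cc1)[C@@H](C)C2 | intermediate
19 | (S)-5-(4,5-dimethoxy-7-methylnaphthalen-1-yl)-6,8-dimethoxy-3-methyl-1,2,3,4-tetrahydroisoquinoline | COc1cc(OC)c(-c2ccc(OC)c3c(OC)cc(C)cc23)c2c1CN[C@@H](C)C2 | target

## Step count

Total step count: 10.
Longest linear sequence: 9 steps (steps 2–10, from 4 to 19).

## Steps most likely to fail

**1. Step 8.**
- **What may go wrong.** The slow transmetalation of the peri-hindered boronate may be outrun by ipso C–N closure of the pendant sulfonamide. It may also be outrun by protodeboronation of the electron-rich boronate, or by proton or hydride termination of the arylpalladium species.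
- **Fallback.** It sets out from 3 and 14 and comes back at 18, using only known reactions and removing the N–H before palladium meets the aryl halide.
- Aziridine 3 is opened at CH2 by commercial 3,5-dimethoxyphenylmagnesium chloride (COc1cc(OC)cc([Mg]Cl)c1) with catalytic CuI in THF (−30 °C → rt, dilute HCl quench). This gives (S)-N-[1-(3,5-dimethoxyphenyl)propan-2-yl]-4-methylbenzenesulfonamide F1.
- Ring B is closed at once with paraformaldehyde and TFA, as in step 9, to give (S)-6,8-dimethoxy-3-methyl-2-tosyl-1,2,3,4-tetrahydroisoquinoline F2.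
- NBS in MeCN should brominate C5 (para to C8-OMe) rather than the more crowded C7 between the two methoxy groups. This gives (S)-5-bromo-6,8-dimethoxy-3-methyl-2-tosyl-1,2,3,4-tetrahydroisoquinoline F3.
- A conventional Suzuki–Miyaura coupling of F3 with 14 (Pd(OAc)2, SPhos, K3PO4, toluene/H2O, 100 °C) gives 18.

**2. Step 10.**
- **What may go wrong.** Electron transfer to an unactivated dialkyl sulfonamide may be sluggish, so that N–S cleavage stalls. Forcing it may begin to reduce the benzylic C1–N bond.
- **Fallback.** It sets out from 16 and comes back at 19, reversing the order of ring closure and desulfonylation.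
- The N–H sulfonamide is acylated with Boc2O and DMAP in MeCN to give tert-butyl (S)-{1-[2-(4,5-dimethoxy-7-methylnaphthalen-1-yl)-3,5-dimethoxyphenyl]propan-2-yl}(tosyl)carbamate F4.
- The acyl-activated N–S bond of F4 is much easier to reduce. Mg in MeOH should therefore give tert-butyl (S)-{1-[2-(4,5-dimethoxy-7-methylnaphthalen-1-yl)-3,5-dimethoxyphenyl]propan-2-yl}carbamate F5.
- HCl in 1,4-dioxane followed by basic work-up frees (S)-1-[2-(4,5-dimethoxy-7-methylnaphthalen-1-yl)-3,5-dimethoxyphenyl]propan-2-amine F6.
- A classical Pictet–Spengler reaction of F6 with one equivalent of aqueous formaldehyde in dilute acid closes the strongly activated C8a position to give 19.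

**3. Step 3.**
- **What may go wrong.** Deprotonation of the C4 methyl group may compete with ortho-metalation. Lithium-to-magnesium exchange may be incomplete. Base may also move the allyl double bond into conjugation.
- **Fallback.** It sets out from 6 (through aryllithium 7) and comes back at 9, replacing the organometallic SN2 step with a cross-coupling.
- Aryllithium 7 is quenched with I2 at −78 °C to give N,N-diethyl-2-iodo-6-methoxy-4-methylbenzamide F7.
- A Stille allylation of F7 with allyltributylstannane (C=CC[Sn](CCCC)(CCCC)CCCC), Pd(PPh3)4, DMF, 90 °C, under neutral conditions gives 9.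

## Further compounds

F1 | step 8 | (S)-N-[1-(3,5-dimethoxyphenyl)propan-2-yl]-4-methylbenzenesulfonamide | COc1cc(OC)cc(C[C@H](C)NS(=O)(=O)c2ccc(C)cc2)c1
F2 | step 8 | (S)-6,8-dimethoxy-3-methyl-2-tosyl-1,2,3,4-tetrahydroisoquinoline | COc1cc(OC)c2c(c1)C[C@H](C)N(S(=O)(=O)c1ccc(C)cc1)C2
F3 | step 8 | (S)-5-bromo-6,8-dimethoxy-3-methyl-2-tosyl-1,2,3,4-tetrahydroisoquinoline | COc1cc(OC)c2c(c1Br)C[C@H](C)N(S(=O)(=O)c1ccc(C)cc1)C2
F4 | step 10 | tert-butyl (S)-{1-[2-(4,5-dimethoxy-7-methylnaphthalen-1-yl)-3,5-dimethoxyphenyl]propan-2-yl}(tosyl)carbamate | COc1cc(OC)c(-c2ccc(OC)c3c(OC)cc(C)cc23)c(C[C@H](C)N(C(=O)OC(C)(C)C)S(=O)(=O)c2ccc(C)cc2)c1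
F5 | step 10 | tert-butyl (S)-{1-[2-(4,5-dimethoxy-7-methylnaphthalen-1-yl)-3,5-dimethoxyphenyl]propan-2-yl}carbamate | COc1cc(OC)c(-c2ccc(OC)c3c(OC)cc(C)cc23)c(C[C@H](C)NC(=O)OC(C)(C)C)c1
F6 | step 10 | (S)-1-[2-(4,5-dimethoxy-7-methylnaphthalen-1-yl)-3,5-dimethoxyphenyl]propan-2-amine | COc1cc(OC)c(-c2ccc(OC)c3c(OC)cc(C)cc23)c(C[C@H](C)N)c1
F7 | step 3 | N,N-diethyl-2-iodo-6-methoxy-4-methylbenzamide | CCN(CC)C(=O)c1c(I)cc(C)cc1OC
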